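**Plan**
1. Retrosynthetic cuts, in order: the C8–prenyl bond (lithiation of C8 between O1 and the C7 oxygen); the O1–C8a bond of ring C; the C3–C4 bond (benzylation of a ring-B arylacetyl imide); the dimethylpyran ring on ring B (prenal annulation of 2,4-dihydroxybenzaldehyde).
2. Feature that allows the O1–C8a closure: in ring A the C7 hydroxyl is para to C4a (the carbon bearing the C4 methylene) and O1 sits on C8a, ortho to C4a and meta to the hydroxyl. Oxidising the corresponding para-alkylphenol to a 4-methoxycyclohexa-2,5-dienone makes C8a (and its twin C5) the β-carbon of an enone within six-ring reach of the C2 hydroxyl, and both β-carbons lead to the same arene.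
3. Forward order: ring-B chromene, one-carbon homologation to the arylacetic acid, auxiliary-controlled benzylation (C3), reduction to the C2 alcohol, dearomatisation of ring A, closure of ring C with rearomatisation, then C8 prenylation and deprotection.
4. Stereochemistry: C3 (R) is set once, by alkylation of the (R)-4-benzyl-2-oxazolidinone imide, and is not touched afterwards; the ring-fusion centres of the dearomatised intermediate vanish on rearomatisation.

Key step: step 10

Assumption: 4-(tert-butyldimethylsilyloxy)benzyl bromide (11) is taken as a purchasable reagent; enol ether 5 is used as an E/Z mixture, which is immaterial because both isomers hydrolyse to the same aldehyde.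

**Step 1**
Reactants: 1 2,4-dihydroxybenzaldehyde; 2 3-methylbut-2-enal
Product: 3 5-hydroxy-2,2-dimethyl-2H-chromene-6-carbaldehyde
Conditions: pyridine, 120 °C
Reagents that add atoms: none
Why: Base-mediated chromenylation of a resorcinol: the C2 hydroxyl is held by a hydrogen bond to the formyl group, so aldol-type C-alkylation at C3, loss of water to an ortho-quinone methide and oxa-6π-electrocyclisation onto the C4 oxygen should give the angular 5-hydroxychromene.

**Step 2**
Reactants: 3 5-hydroxy-2,2-dimethyl-2H-chromene-6-carbaldehyde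
Product: 4 2,2-dimethyl-5-(triisopropylsilyloxy)-2H-chromene-6-carbaldehyde
Conditions: TIPSOTf, 2,6-lutidine, CH2Cl2, 0 °C → rt
Reagents that add atoms: triisopropylsilyl trifluoromethanesulfonate, CC(C)[Si](OS(=O)(=O)C(F)(F)F)(C(C)C)C(C)C
Why: Silylation of the hindered phenol with a silyl triflate; the TIPS ether should survive the acid, enolate, hydride and carbonate steps, keeps ring B inert to the oxidant of step 9, and leaves with fluoride in step 10.

**Step 3**
Reactants: 4 2,2-dimethyl-5-(triisopropylsilyloxy)-2H-chromene-6-carbaldehyde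
Product: 5 6-(2-methoxyvinyl)-2,2-dimethyl-5-(triisopropylsilyloxy)-2H-chromene (E/Z mixture)
Conditions: Ph3P(CH2OMe)Cl, KOtBu, THF, 0 °C → rt
Reagents that add atoms: (methoxymethyl)triphenylphosphonium chloride, COC[P+](c1ccccc1)(c1ccccc1)c1ccccc1.[Cl-]
Why: Wittig methoxymethylenation is the standard one-carbon homologation of an aryl aldehyde and should tolerate the aryl silyl ether and the chromene.

**Step 4**
Reactants: 5 6-(2-methoxyvinyl)-2,2-dimethyl-5-(triisopropylsilyloxy)-2H-chromene
Product: 7 2-[2,2-dimethyl-5-(triisopropylsilyloxy)-2H-chromen-6-yl]acetic acid, via arylacetaldehyde 6 (not isolated)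
Conditions: 2 M HCl, THF, rt; then NaClO2, NaH2PO4, 2-methyl-2-butene, t-BuOH/H2O, 0 °C → rt
Reagents that add atoms: water, O; sodium chlorite, [Na+].[O-]Cl=O
Why: Acid hydrolysis of the enol ether followed directly by Pinnick oxidation avoids storing the self-condensing arylacetaldehyde, and the alkene scavenger protects the chromene double bond from hypochlorous acid.

**Step 5**
Reactants: 7 2-[2,2-dimethyl-5-(triisopropylsilyloxy)-2H-chromen-6-yl]acetic acid; 8 (R)-4-benzyl-2-oxazolidinone
Product: 10 (R)-4-benzyl-3-{2-[2,2-dimethyl-5-(triisopropylsilyloxy)-2H-chromen-6-yl]acetyl}oxazolidin-2-one, via mixed anhydride 9 (not isolated)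
Conditions: pivaloyl chloride, Et3N, THF, −20 °C; then 8, LiCl, −20 °C → rt
Reagents that add atoms: none
Why: N-Acylation of the oxazolidinone through the mixed pivalic anhydride is the usual mild way to attach an Evans auxiliary to an arylacetic acid.

**Step 6**
Reactants: 10 (R)-4-benzyl-3-{2-[2,2-dimethyl-5-(triisopropylsilyloxy)-2H-chromen-6-yl]acetyl}oxazolidin-2-one; 11 4-(tert-butyldimethylsilyloxy)benzyl bromide
Product: 13 (R)-4-benzyl-3-{(R)-3-[4-(tert-butyldimethylsilyloxy)phenyl]-2-[2,2-dimethyl-5-(triisopropylsilyloxy)-2H-chromen-6-yl]propanoyl}oxazolidin-2-one, via sodium enolate 12 (not isolated)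
Conditions: NaN(SiMe3)2, THF, −78 °C; then 11, −78 → −40 °C
Reagents that add atoms: none
Why: Evans asymmetric alkylation: the chelated (Z)-sodium enolate is benzylated on the face opposite the benzyl group of the (R)-auxiliary, which should set C3 as (R).

**Step 7**
Reactants: 13 alkylated imide
Product: 14 (R)-3-[4-(tert-butyldimethylsilyloxy)phenyl]-2-[2,2-dimethyl-5-(triisopropylsilyloxy)-2H-chromen-6-yl]propan-1-ol
Conditions: LiBH4, H2O (1 equiv), Et2O, 0 °C
Reagents that add atoms: none
Why: Reductive cleavage of the N-acyl oxazolidinone with LiBH4 should give the primary alcohol at 0 °C without epimerising the α-aryl centre, and the auxiliary is recovered.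

**Step 8**
Reactants: 14 primary alcohol
Product: 16 4-{(R)-3-(tert-butyldimethylsilyloxy)-2-[2,2-dimethyl-5-(triisopropylsilyloxy)-2H-chromen-6-yl]propyl}phenol, via tris-silyl ether 15 (not isolated)
Conditions: TBSCl, imidazole, DMF, rt; then Cs2CO3 (0.3 equiv), H2O (DMF/H2O 10:1), rt
Reagents that add atoms: tert-butyldimethylsilyl chloride, CC(C)(C)[Si](C)(C)Cl
Why: Silylation of the primary alcohol followed by carbonate-mediated cleavage of the unhindered phenolic TBS ether (the alkyl TBS ether and the doubly ortho-substituted aryl TIPS ether should stay) frees the ring-A phenol while masking the alcohol, which would otherwise spirocyclise onto the para carbon in step 9.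

**Step 9**
Reactants: 16 ring-A phenol
Product: 17 4-{(R)-3-(tert-butyldimethylsilyloxy)-2-[2,2-dimethyl-5-(triisopropylsilyloxy)-2H-chromen-6-yl]propyl}-4-methoxycyclohexa-2,5-dien-1-one
Conditions: PhI(OAc)2, MeOH, 0 °C
Reagents that add atoms: methanol, CO
Why: Oxidative dearomatisation of a para-alkylphenol with PhI(OAc)2 in methanol (para-quinol ether formation); only the free ring-A phenol can bind the iodane, and methanol traps the para carbon.

**Step 10**
Reactants: 17 4-methoxycyclohexadienone
Product: 20 (R)-3-(5-hydroxy-2,2-dimethyl-2H-chromen-6-yl)chroman-7-ol, via hydroxy dienone 18 (not isolated), via oxa-Michael adduct 19 (not isolated)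
Conditions: Bu4NF (3 equiv), THF, 0 °C → rt; aqueous work-up; then TsOH·H2O (20 mol %), CH2Cl2, 0 °C → rt
Reagents that add atoms: none
Why: Fluoride removes both silyl groups, and under these basic conditions the C2 alkoxide adds to a β-carbon of the cross-conjugated dienone (intramolecular oxa-Michael addition, 6-exo-trig, cis-fused adduct), which forms the O1–C8a bond and ring C. Acid then enolises the ketone toward C8 and ionises the C4a–OMe bond, and loss of the C8a proton from the cyclohexadienyl cation restores ring A as the 7-hydroxychroman; the net result is a formal oxidative coupling of an alcohol oxygen with a phenol carbon meta to the hydroxyl, two nucleophilic centres joined through umpolung of the phenol. The closest known reactions are the intramolecular oxa-Michael cyclisations of 4-substituted cyclohexa-2,5-dienones and the dearomatisation, Michael addition, rearomatisation sequences of para-quinol ethers that give meta-substituted phenols. No lasting stereocentre is created, since C4a and C8a become trigonal again and C3 is a spectator that keeps its (R) configuration. Regioselectivity needs no control because the two enone arms are constitutionally equivalent and converge on the same arene, and the choice between alkoxide closure (six-membered) and ring-B phenoxide closure (seven-membered) rests on ring size. Cyclising under base before any acid is added keeps the open quinol ether away from acid, where a dienone-phenol 1,2-shift could compete.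

**Step 11**
Reactants: 20 diphenol
Product: 21 (R)-7-(methoxymethoxy)-3-[5-(methoxymethoxy)-2,2-dimethyl-2H-chromen-6-yl]chromane
Conditions: NaH, MOMCl, DMF, 0 °C → rt
Reagents that add atoms: chloromethyl methyl ether, COCCl
Why: Williamson-type etherification of both phenoxides; the MOM groups survive organolithium chemistry and the one on C7 serves as the directing group in step 12.

**Step 12**
Reactants: 21 bis-MOM ether
Product: 23 (R)-7-(methoxymethoxy)-3-[5-(methoxymethoxy)-2,2-dimethyl-2H-chromen-6-yl]-8-(3-methylbut-2-en-1-yl)chromane, via aryllithium 22 (not isolated)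
Conditions: n-BuLi, THF, −20 → 0 °C; then 1-bromo-3-methylbut-2-ene, −78 °C → rt
Reagents that add atoms: 1-bromo-3-methylbut-2-ene, CC(C)=CCBr
Why: Directed ortho-metalation: C8–H lies between the chroman oxygen O1 and the C7 OMOM group, so cooperative coordination should direct n-BuLi there (ring B has no hydrogen ortho to its OMOM group), and the aryllithium is alkylated at the primary carbon of prenyl bromide.

**Step 13**
Reactants: 23 prenylated bis-MOM ether
Product: 24 (R)-3-(5-hydroxy-2,2-dimethyl-2H-chromen-6-yl)-8-(3-methylbut-2-en-1-yl)chroman-7-ol (CNP0263294.2)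
Conditions: HCl (3 M in MeOH), 0 °C → rt
Reagents that add atoms: none
Why: Acid-catalysed acetal exchange with methanol removes both MOM groups; the low temperature is meant to keep the ortho-prenylphenol from cyclising and the chromene from adding methanol.

**Compound list**
1 | 2,4-dihydroxybenzaldehyde | O=Cc1ccc(O)cc1O | starting material
2 | 3-methylbut-2-enal | CC(C)=CC=O | starting material
3 | 5-hydroxy-2,2-dimethyl-2H-chromene-6-carbaldehyde | CC1(C)C=Cc2c(O1)ccc(C=O)c2O | intermediate
4 | 2,2-dimethyl-5-(triisopropylsilyloxy)-2H-chromene-6-carbaldehyde | CC1(C)C=Cc2c(O1)ccc(C=O)c2O[Si](C(C)C)(C(C)C)C(C)C | intermediate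
5 | 6-(2-methoxyvinyl)-2,2-dimethyl-5-(triisopropylsilyloxy)-2H-chromene (E/Z mixture) | COC=Cc1ccc2OC(C)(C)C=Cc2c1O[Si](C(C)C)(C(C)C)C(C)C | intermediate
6 | 2-[2,2-dimethyl-5-(triisopropylsilyloxy)-2H-chromen-6-yl]acetaldehyde (formed in the flask) | O=CCc1ccc2OC(C)(C)C=Cc2c1O[Si](C(C)C)(C(C)C)C(C)C | intermediate
7 | 2-[2,2-dimethyl-5-(triisopropylsilyloxy)-2H-chromen-6-yl]acetic acid | OC(=O)Cc1ccc2OC(C)(C)C=Cc2c1O[Si](C(C)C)(C(C)C)C(C)C | intermediate
8 | (R)-4-benzyl-2-oxazolidinone | O=C1N[C@H](Cc2ccccc2)CO1 | starting material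
9 | mixed anhydride of acid 7 with pivalic acid (formed in the flask) | CC(C)(C)C(=O)OC(=O)Cc1ccc2OC(C)(C)C=Cc2c1O[Si](C(C)C)(C(C)C)C(C)C | intermediate
10 | (R)-4-benzyl-3-{2-[2,2-dimethyl-5-(triisopropylsilyloxy)-2H-chromen-6-yl]acetyl}oxazolidin-2-one | O=C(Cc1ccc2OC(C)(C)C=Cc2c1O[Si](C(C)C)(C(C)C)C(C)C)N1[C@H](Cc2ccccc2)COC1=O | intermediate
11 | 4-(tert-butyldimethylsilyloxy)benzyl bromide | BrCc1ccc(O[Si](C)(C)C(C)(C)C)cc1 | starting material
12 | (Z)-sodium enolate of imide 10 (formed in the flask) | [Na+].[O-]/C(=C\c1ccc2OC(C)(C)C=Cc2c1O[Si](C(C)C)(C(C)C)C(C)C)N1[C@H](Cc2ccccc2)COC1=O | intermediate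
13 | (R)-4-benzyl-3-{(R)-3-[4-(tert-butyldimethylsilyloxy)phenyl]-2-[2,2-dimethyl-5-(triisopropylsilyloxy)-2H-chromen-6-yl]propanoyl}oxazolidin-2-one | O=C([C@H](Cc1ccc(O[Si](C)(C)C(C)(C)C)cc1)c1ccc2OC(C)(C)C=Cc2c1O[Si](C(C)C)(C(C)C)C(C)C)N1[C@H](Cc2ccccc2)COC1=O | intermediate
14 | (R)-3-[4-(tert-butyldimethylsilyloxy)phenyl]-2-[2,2-dimethyl-5-(triisopropylsilyloxy)-2H-chromen-6-yl]propan-1-ol | OC[C@H](Cc1ccc(O[Si](C)(C)C(C)(C)C)cc1)c1ccc2OC(C)(C)C=Cc2c1O[Si](C(C)C)(C(C)C)C(C)C | intermediate
15 | tert-butyldimethylsilyl ether of alcohol 14 (tris-silyl ether, formed in the flask) | CC(C)(C)[Si](C)(C)OC[C@H](Cc1ccc(O[Si](C)(C)C(C)(C)C)cc1)c1ccc2OC(C)(C)C=Cc2c1O[Si](C(C)C)(C(C)C)C(C)C | intermediate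
16 | 4-{(R)-3-(tert-butyldimethylsilyloxy)-2-[2,2-dimethyl-5-(triisopropylsilyloxy)-2H-chromen-6-yl]propyl}phenol | CC(C)(C)[Si](C)(C)OC[C@H](Cc1ccc(O)cc1)c1ccc2OC(C)(C)C=Cc2c1O[Si](C(C)C)(C(C)C)C(C)C | intermediate
17 | 4-{(R)-3-(tert-butyldimethylsilyloxy)-2-[2,2-dimethyl-5-(triisopropylsilyloxy)-2H-chromen-6-yl]propyl}-4-methoxycyclohexa-2,5-dien-1-one | CC(C)(C)[Si](C)(C)OC[C@H](CC1(OC)C=CC(=O)C=C1)c1ccc2OC(C)(C)C=Cc2c1O[Si](C(C)C)(C(C)C)C(C)C | intermediate
18 | 4-[(R)-3-hydroxy-2-(5-hydroxy-2,2-dimethyl-2H-chromen-6-yl)propyl]-4-methoxycyclohexa-2,5-dien-1-one (formed in the flask) | OC[C@H](CC1(OC)C=CC(=O)C=C1)c1ccc2OC(C)(C)C=Cc2c1O | intermediate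
19 | (3R)-3-(5-hydroxy-2,2-dimethyl-2H-chromen-6-yl)-4a-methoxy-2,3,4,4a,8,8a-hexahydro-7H-chromen-7-one (cis-fused, both ring-fusion diastereomers, formed in the flask) | O=C1CC2OC[C@@H](c3ccc4OC(C)(C)C=Cc4c3O)CC2(OC)C=C1 | intermediate
20 | (R)-3-(5-hydroxy-2,2-dimethyl-2H-chromen-6-yl)chroman-7-ol | Oc1ccc2c(c1)OC[C@@H](c1ccc3OC(C)(C)C=Cc3c1O)C2 | intermediate
21 | (R)-7-(methoxymethoxy)-3-[5-(methoxymethoxy)-2,2-dimethyl-2H-chromen-6-yl]chromane | COCOc1ccc2c(c1)OC[C@@H](c1ccc3OC(C)(C)C=Cc3c1OCOC)C2 | intermediate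
22 | 8-lithio derivative of 21 (formed in the flask) | [Li]c1c(OCOC)ccc2c1OC[C@@H](c1ccc3OC(C)(C)C=Cc3c1OCOC)C2 | intermediate
23 | (R)-7-(methoxymethoxy)-3-[5-(methoxymethoxy)-2,2-dimethyl-2H-chromen-6-yl]-8-(3-methylbut-2-en-1-yl)chromane | CC(C)=CCc1c(OCOC)ccc2c1OC[C@@H](c1ccc3OC(C)(C)C=Cc3c1OCOC)C2 | intermediate
24 | (R)-3-(5-hydroxy-2,2-dimethyl-2H-chromen-6-yl)-8-(3-methylbut-2-en-1-yl)chroman-7-ol (CNP0263294.2) | CC(C)=CCc1c(O)ccc2c1OC[C@@H](c1ccc3c(c1O)C=CC(C)(C)O3)C2 | target

**Step count and risks**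
Total steps: 13. Longest linear sequence: 13 steps (1 → 24); compounds 2, 8 and 11 are bought.

Steps most likely to fail:

Step 10. On acidification the oxa-Michael adduct may revert to the open quinol ether, which can then undergo a dienone-phenol 1,2-shift or fail to lose methanol. The fallback forms the same aryl–oxygen bond by palladium-catalysed cross-coupling of an aryl bromide; it sets out from imide 10 and comes back at 20. 3-Bromo-4-methylphenol would be silylated (TBSCl, imidazole) to (3-bromo-4-methylphenoxy)(tert-butyl)dimethylsilane F1 and brominated at the benzylic position (NBS, AIBN, PhCF3, 80 °C) to [3-bromo-4-(bromomethyl)phenoxy](tert-butyl)dimethylsilane F2. The sodium enolate 12 of imide 10 would be alkylated with F2 to the bromoaryl imide F3, and LiBH4 would give the bromo alcohol F4. Pd(OAc)2 with 2-(di-tert-butylphosphino)-1,1'-binaphthyl and Cs2CO3 in toluene at 80 °C should close ring C by intramolecular C–O coupling to the bis-silylated chroman F5, and Bu4NF would then give 20.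

Step 9. The iodane may oxidise the electron-rich ring B or the benzylic C4–H (quinone methide formation) instead of giving clean para-methoxylation. The fallback dearomatises through a peroxide instead; it sets out from phenol 16 and comes back at 20. KHSO5 (as the triple salt 2KHSO5·KHSO4·K2SO4) with NaHCO3 in MeCN/H2O should give the para-peroxyquinol F6, which Na2S2O3 would reduce to the para-quinol F7. Bu4NF would then remove both silyl groups to the open quinol F8, which should cyclise in the same flask to the 4a-hydroxy oxa-Michael adduct F9, and TsOH·H2O would dehydrate F9 to 20.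

Step 13. During acetal cleavage the acid may cyclise the prenyl group onto the C7 hydroxyl or add methanol to the chromene double bond. The fallback avoids phenol protection and acid altogether by delivering the prenyl group through a sigmatropic shift; it sets out from diphenol 20 and comes back at 24. The unhindered C7 hydroxyl would be alkylated with 3-chloro-3-methylbut-1-yne (DBU, CuCl2 cat., MeCN, 0 °C) to the 7-O-(2-methylbut-3-yn-2-yl) ether F10. Semi-hydrogenation (H2, Pd/CaCO3 poisoned with Pb(OAc)2, quinoline, EtOAc) would give the 7-O-(2-methylbut-3-en-2-yl) ether F11, and heating F11 in N,N-diethylaniline at about 120 °C should trigger the aromatic Claisen rearrangement to C8 and give 24; any C6 isomer would have to be separated.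

**Further compounds**
F1 | step 10 | (3-bromo-4-methylphenoxy)(tert-butyl)dimethylsilane | Cc1ccc(O[Si](C)(C)C(C)(C)C)cc1Br
F2 | step 10 | [3-bromo-4-(bromomethyl)phenoxy](tert-butyl)dimethylsilane | BrCc1ccc(O[Si](C)(C)C(C)(C)C)cc1Br
F3 | step 10 | (R)-4-benzyl-3-{(R)-3-[2-bromo-4-(tert-butyldimethylsilyloxy)phenyl]-2-[2,2-dimethyl-5-(triisopropylsilyloxy)-2H-chromen-6-yl]propanoyl}oxazolidin-2-one | O=C([C@H](Cc1ccc(O[Si](C)(C)C(C)(C)C)cc1Br)c1ccc2OC(C)(C)C=Cc2c1O[Si](C(C)C)(C(C)C)C(C)C)N1[C@H](Cc2ccccc2)COC1=O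
F4 | step 10 | (R)-3-[2-bromo-4-(tert-butyldimethylsilyloxy)phenyl]-2-[2,2-dimethyl-5-(triisopropylsilyloxy)-2H-chromen-6-yl]propan-1-ol | OC[C@H](Cc1ccc(O[Si](C)(C)C(C)(C)C)cc1Br)c1ccc2OC(C)(C)C=Cc2c1O[Si](C(C)C)(C(C)C)C(C)C
F5 | step 10 | (R)-7-(tert-butyldimethylsilyloxy)-3-[2,2-dimethyl-5-(triisopropylsilyloxy)-2H-chromen-6-yl]chromane | CC(C)(C)[Si](C)(C)Oc1ccc2c(c1)OC[C@@H](c1ccc3OC(C)(C)C=Cc3c1O[Si](C(C)C)(C(C)C)C(C)C)C2
F6 | step 9 | 4-{(R)-3-(tert-butyldimethylsilyloxy)-2-[2,2-dimethyl-5-(triisopropylsilyloxy)-2H-chromen-6-yl]propyl}-4-hydroperoxycyclohexa-2,5-dien-1-one | CC(C)(C)[Si](C)(C)OC[C@H](CC1(OO)C=CC(=O)C=C1)c1ccc2OC(C)(C)C=Cc2c1O[Si](C(C)C)(C(C)C)C(C)C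
F7 | step 9 | 4-{(R)-3-(tert-butyldimethylsilyloxy)-2-[2,2-dimethyl-5-(triisopropylsilyloxy)-2H-chromen-6-yl]propyl}-4-hydroxycyclohexa-2,5-dien-1-one | CC(C)(C)[Si](C)(C)OC[C@H](CC1(O)C=CC(=O)C=C1)c1ccc2OC(C)(C)C=Cc2c1O[Si](C(C)C)(C(C)C)C(C)C
F8 | step 9 | 4-hydroxy-4-[(R)-3-hydroxy-2-(5-hydroxy-2,2-dimethyl-2H-chromen-6-yl)propyl]cyclohexa-2,5-dien-1-one | OC[C@H](CC1(O)C=CC(=O)C=C1)c1ccc2OC(C)(C)C=Cc2c1O
F9 | step 9 | (3R)-4a-hydroxy-3-(5-hydroxy-2,2-dimethyl-2H-chromen-6-yl)-2,3,4,4a,8,8a-hexahydro-7H-chromen-7-one (cis-fused) | O=C1CC2OC[C@@H](c3ccc4OC(C)(C)C=Cc4c3O)CC2(O)C=C1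
F10 | step 13 | (R)-2,2-dimethyl-6-[7-(2-methylbut-3-yn-2-yloxy)chroman-3-yl]-2H-chromen-5-ol | C#CC(C)(C)Oc1ccc2c(c1)OC[C@@H](c1ccc3OC(C)(C)C=Cc3c1O)C2
F11 | step 13 | (R)-2,2-dimethyl-6-[7-(2-methylbut-3-en-2-yloxy)chroman-3-yl]-2H-chromen-5-ol | C=CC(C)(C)Oc1ccc2c(c1)OC[C@@H](c1ccc3OC(C)(C)C=Cc3c1O)C2
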